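Amber holds 20 mM of substrate, 30.0 mM of second reagent and 5.00 mM of partner, and the other flasks raise the partner charge up to 80.0 mM in green.

| flask | substrate | partner | second reagent | time |
|---|---|---|---|---|
| amber | 20 mM | 5.00 mM | 30.0 mM | 2.0 h |
| ochre | 20 mM | 10.0 mM | 30.0 mM | 2.0 h |
| red | 20 mM | 20.0 mM | 30.0 mM | 2.0 h |
| teal | 20 mM | 40.0 mM | 30.0 mM | 2.0 h |
| green | 20 mM | 80.0 mM | 30.0 mM | 2.0 h |

    substrate + partner → intermediate (k1 = 0.0128 /M/s)
    second reagent + intermediate → target (k2 = 0.00558 /M/s)
    partner + target → over-reaction product (k3 = 0.00675 /M/s)

- "hardly changes" means that all values lie within two and a half points (for a concentration: within two and a half percent of the largest)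
- run time (amber): 2.0 h

- amount of target at the end, in percent of the substrate charged for amber, ochre, red, teal, green, in this order
- how the row runs (hardly changes / rises, then falls / falls, then rises / falls all the way / rises all the way)

1. We turn the question round and ask what the given numbers must say for the row to rise to the end. Partner feeds step 1, but it also eats target in step 3. At 24.8 mM of partner, a target molecule is eaten by step 3 as fast as an intermediate molecule becomes target by step 2 with second reagent as charged. We call this the balance charge, a selectivity factor written as a concentration.

2. We take a row rising to the end to ask that green's charge stand below the balance charge. Instead it stands 3.23 times above it. Red lies below and teal above, so we commit to a row that rises, then falls.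

3. Green can be reckoned. Substrate's half-life by step 1 is 0.188 h, much shorter than the run, so we treat that step as over at once. That leaves 0.0600 M of partner free. As a rough estimate we hold second reagent at its charge and partner at that remainder, so that target is made at m = 0.603 /h and eaten at n = 1.46 /h. For step 2 this pseudo-first-order treatment is crude: second reagent is charged at just 1.50 times the substrate. The target share m/(n−m)·(exp(−m t) − exp(−n t)) comes to 17.3% at 2.0 h.

4. The forecast gives 9.6%, 17%, 26%, 29% and 19%, a row that rises, then falls, on the ground that “At low partner, the partner is limiting and the target yield climbs with the charge”. Its green value is higher than ours.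

5. The simulation gives 9.66%, 17.1%, 26.0%, 28.4% and 16.7%, a row that rises, then falls, turning at a read 32 mM. In amber, at charged concentrations, intermediate has a half-life of 1.2 h by step 2 and target 5.7 h by step 3, a ratio of 4.96, which is the balance charge over amber's partner, 4.96, and amber ends with target at 9.66% against over-reaction product at 0.329%. In green, the partner left at the end, 52.6 mM, stands 2.12 times above the balance charge, and over-reaction product ends at 37.4% against target at 16.7%.

The constants were drawn at random within sensible limits; the flask was simulated.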